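The ratio of two rates tells what Thursday's flask can still make: how fast the logarithm of the fraction left falls, over how fast that first rate itself dies away.

common to all: free catalyst 0.10 mM
- Thursday's: substrate 0.10 M; temperature 40 °C; the very flask that is asked about, followed so far
- Wednesday's: substrate 0.067 M; temperature 35 °C; run made earlier
- flask: substrate 0.10 M; temperature 40 °C; time 1.5 h

Thursday's run (percent of the substrate charged)

| time / min | product / % |
|---|---|
| 3.00 | 2 |
| 8.00 | 19 |
| 15.0 | 31 |
| 25.0 | 48 |
| 30.0 | 49 |
| 40.0 | 57 |
| 50.0 | 60 |

Wednesday's run (percent of the substrate charged)

| time / s | product / % |
|---|---|
| 10.0 | 0 |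
| 20.0 | 3 |
| 30.0 | 0 |
| 50.0 | 0 |
| 80.0 | 0 |
| 90.0 | 0 |
| 120 | 3 |

(each reading ± 2 percentage points)

- product that was removed still counts
- steps thought possible: substrate -> intermediate; free catalyst + intermediate -> free catalyst + product; free catalyst -> spent catalyst
- additions bring no volume worth counting

- cedar: at 1.5 h take out 90 % of the product then present, then wait 25 min
- alder: at 1.5 h add free catalyst, 100 % of the amount charged, then wait 25 min
- ash: change nothing and wait 25 min more
- birch: at 1.5 h raise the temperature by 15 K, then wait 25 min

1. product, in percent of the substrate first charged, at 1.5 h
2. what to do for the largest gain in product; "none" if nothing gains more than 2 percentage points (cedar / alder / ash / birch / none)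
3. product present, with what was taken out counted in, in percent of the substrate first charged, after ash
4. product present, with what was taken out counted in, in percent of the substrate first charged, after birch

Take the main step by itself first. At steady c(free catalyst) the conversion of intermediate is pseudo-first-order, so L, the fraction of the charge not yet product, falls on a straight line in ln L. Thursday's readings between 15.0 min and 25.0 min give a slope of 0.0283 min⁻¹.

Now add the loss of free catalyst to spent catalyst. Between 40.0 min and 50.0 min the slope is 0.00723 min⁻¹, smaller than the earlier one. The two intervals lie 25.0 min apart, so the slope dies at 0.0546 min⁻¹. The reach, the further fall in ln L that the free catalyst present can still bring before it is spent, is slope over dying rate; at the last reading it is 0.101. This is a rough reading, since the late slope rests on a gain of 3 percentage points with a scatter of 2 points on each reading.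

Last comes substrate to intermediate. It feeds the early slope while it lasts and so holds that slope down, which makes the dying rate a low reading. Wednesday's run is too short to add a temperature effect.

This reckoning leaves L at 36.6 % at 1.5 h, so product stands at 63.4 %. The reach has then shrunk to 0.0114, and ash gains 0.31 points, less than the margin. Cedar gains what ash gains, 0.31 points, as product enters no step as a reactant. Alder restores the reach of a full charge, 1.54, which takes product to 88.4 %, a gain of 25 points.

The forecast gave 67 %, 68.5 % after ash, 69 % after birch, and chose alder: “Fresh catalyst restarts conversion of the stranded intermediate”.

The flask gives 61.7 %, 61.8 % after ash and 61.7 % after birch, and alder is best, with a gain of 32 points.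

    substrate → intermediate (k = 0.0800 min⁻¹, Ea = 89.0 kJ mol⁻¹)
    free catalyst + intermediate → free catalyst + product (k = 1500 L mol⁻¹ min⁻¹, Ea = 45.0 kJ mol⁻¹)
    free catalyst → spent catalyst (k = 0.0700 min⁻¹, Ea = 104 kJ mol⁻¹)
    (constants at 40 °C)

In Thursday's flask the intermediate's half-life by the catalysed step alone, with the catalyst as charged, is 4.6 min, against 9.9 min for free catalyst by its own step alone, a ratio of 2.14, which is the reach of a fresh charge. The reach, read as 0.101 at the last reading, comes from these constants at 1.5 h to 2.14 times the 0.184 % of the catalyst still free, which is 0.00393; on the 38.2 % of intermediate standing then in Thursday's flask it is worth 0.12 points in the further wait, and ash brings 0.12 points. The ratio 2.14 on that same intermediate gives 32 points for alder, whose simulated gain is 32 points.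

(All runs were generated by integration for substances that don't exist, and the scatter is random.)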